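**Retrosynthetic overview**
1. Target 16 ⇐ acetylation at C10 and hydroxyl-directed epoxidation of cycloheptenol 14; ring B (seven-membered) is closed last, by ring-closing metathesis at C8=C9 of diene 13.
2. 13 ⇐ reagent-controlled reduction of vinyl ketone 12 (sets C10); 12 is the C6 isovalerate of diol 11.
3. Key bond C1–C10: 11 ⇐ tertiary boronic ester 7 + lithiated methoxyallene 8. The boron-bearing carbon is the former enone β-carbon (a homoenolate equivalent) and migrates with retention onto an acryloyl anion equivalent, joining two normally electrophilic carbons and creating the quaternary center.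
4. 7 ⇐ isopropyl addition to ketone 6 ⇐ one-pot enantioselective conjugate borylation of enone 3 and boron-enolate aldol with aldehyde 2 (sets C1, C5, C6).
5. Ring order: ring A (five-membered) comes from 3; ring B is closed in step 7; the epoxide is added in step 8.

Numbering in the text: daucane positions (C1 methyl-bearing ring-fusion carbon, C4 isopropyl carbinol, C5 ring-fusion CH, C6 isovalerate carbon, C8/C9 epoxide carbons, C10 acetate carbon); α is the face opposite the C1 methyl group.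
Assumption: (R,R)-QuinoxP* is taken as the ligand enantiomer that gives the (3R)-boronate 6; if the sense of induction is the reverse, (S,S)-QuinoxP* is used.

**Route**

Step 1
Reactants: 1 3-methylbut-3-en-1-ol
Product: 2 3-methylbut-3-enal
Conditions: Dess–Martin periodinane (1.1 equiv), CH2Cl2, 0 °C to rt; filtered through basic alumina, cold solution used at once
Reagents that add atoms: none
Why: Dess–Martin oxidation of the primary alcohol runs under neutral conditions, so the β,γ-double bond does not move into conjugation; no stereocenter is formed.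

Step 2
Reactants: 3 3-methylcyclopent-2-en-1-one; 2 3-methylbut-3-enal
Product: 6 (2S,3R)-2-[(1S)-1-hydroxy-3-methylbut-3-en-1-yl]-3-methyl-3-(4,4,5,5-tetramethyl-1,3,2-dioxaborolan-2-yl)cyclopentan-1-one, via boron enolate 4 (not isolated), via boryl aldolate 5 (not isolated)
Conditions: B2pin2 (1.05 equiv), [Cu(MeCN)4]PF6 (5 mol%), (R,R)-QuinoxP* (6 mol%), LiOtBu (10 mol%), THF–DMSO 4:1, rt; then 2 (1.5 equiv), 0 °C; aq NH4Cl
Reagents that add atoms: bis(pinacolato)diboron CC1(C)OB(OC1(C)C)B1OC(C)(C)C(C)(C)O1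
Why: Ligand-controlled copper-boryl 1,4-addition (enantioselective conjugate borylation) sets C1 and turns the electrophilic enone β-carbon into a nucleophilic C–B carbon, and the regiodefined ring (E)-boron enolate 4 then adds to 2 in a chair Zimmerman–Traxler aldol on the face anti to the C–B bond, fixing C5 (trans to boron) and C6 (anti aldol).

Step 3
Reactants: 6 (2S,3R)-2-[(1S)-1-hydroxy-3-methylbut-3-en-1-yl]-3-methyl-3-(4,4,5,5-tetramethyl-1,3,2-dioxaborolan-2-yl)cyclopentan-1-one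
Product: 7 (1R,2S,3R)-2-[(1S)-1-hydroxy-3-methylbut-3-en-1-yl]-3-methyl-1-(propan-2-yl)-3-(4,4,5,5-tetramethyl-1,3,2-dioxaborolan-2-yl)cyclopentan-1-ol
Conditions: i-PrMgCl (3.2 equiv), anhydrous CeCl3 (3.5 equiv), THF, −78 to −40 °C; aq NH4Cl
Reagents that add atoms: isopropylmagnesium chloride CC(C)[Mg]Cl
Why: Organocerium (Imamoto) 1,2-addition suppresses enolization and retro-aldol of the β-alkoxide ketone, and the isopropyl group enters from the α-face, anti to the vicinal C5 side chain, giving the 4β-hydroxyl cis to C6.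

Step 4
Reactants: 7 (1R,2S,3R)-2-[(1S)-1-hydroxy-3-methylbut-3-en-1-yl]-3-methyl-1-(propan-2-yl)-3-(4,4,5,5-tetramethyl-1,3,2-dioxaborolan-2-yl)cyclopentan-1-ol; 8 methoxyallene (1-methoxypropa-1,2-diene)
Product: 11 1-[(1S,2S,3R)-3-hydroxy-2-[(1S)-1-hydroxy-3-methylbut-3-en-1-yl]-1-methyl-3-(propan-2-yl)cyclopentyl]prop-2-en-1-one, via allenyl boronate complex 9 (not isolated), via methoxyallyl boronic ester 10 (not isolated)
Conditions: 8 (4 equiv), n-BuLi (3.8 equiv), THF, −78 °C; add 7, −78 °C; AcOH, −78 °C to rt; then 30% H2O2, pH 7 phosphate buffer, THF, 0 °C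
Reagents that add atoms: hydrogen peroxide OO
Why: Lithiated methoxyallene (an acryloyl anion equivalent) adds to boron, and protonation of complex 9 triggers a stereoretentive 1,2-metallate shift of the tertiary carbon (Matteson/Zweifel-type boronate rearrangement) that joins C1 to C10 and creates the quaternary center with retention, after which C–B oxidation of 10 and loss of methanol release the vinyl ketone.

Step 5
Reactants: 11 1-[(1S,2S,3R)-3-hydroxy-2-[(1S)-1-hydroxy-3-methylbut-3-en-1-yl]-1-methyl-3-(propan-2-yl)cyclopentyl]prop-2-en-1-one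
Product: 12 (1S)-1-[(1S,2R,5S)-2-hydroxy-5-methyl-2-(propan-2-yl)-5-(prop-2-enoyl)cyclopentyl]-3-methylbut-3-en-1-yl 3-methylbutanoate
Conditions: (i-BuCO)2O (1.5 equiv), DMAP (0.1 equiv), pyridine, CH2Cl2, 0 °C to rt
Reagents that add atoms: 3-methylbutanoic anhydride CC(C)CC(=O)OC(=O)CC(C)C
Why: DMAP-catalysed acylation (nucleophilic acyl transfer) esterifies the only secondary hydroxyl (C6) and leaves the tertiary C4 hydroxyl untouched; no stereocenter is affected.

Step 6
Reactants: 12 (1S)-1-[(1S,2R,5S)-2-hydroxy-5-methyl-2-(propan-2-yl)-5-(prop-2-enoyl)cyclopentyl]-3-methylbut-3-en-1-yl 3-methylbutanoate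
Product: 13 (1S)-1-[(1S,2R,5S)-2-hydroxy-5-[(1R)-1-hydroxyprop-2-en-1-yl]-5-methyl-2-(propan-2-yl)cyclopentyl]-3-methylbut-3-en-1-yl 3-methylbutanoate
Conditions: (S)-2-methyl-CBS-oxazaborolidine (0.3 equiv), catecholborane (2.5 equiv), toluene, −78 °C; MeOH quench
Reagents that add atoms: none
Why: Corey–Bakshi–Shibata reduction, with the tert-alkyl group as the large and vinyl as the small ketone substituent, delivers hydride 1,2 to give the (10R)-carbinol, the same sense as Felkin–Anh attack anti to C5 (matched case), and catecholborane at −78 °C spares the alkenes and the ester.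

Step 7
Reactants: 13 (1S)-1-[(1S,2R,5S)-2-hydroxy-5-[(1R)-1-hydroxyprop-2-en-1-yl]-5-methyl-2-(propan-2-yl)cyclopentyl]-3-methylbut-3-en-1-yl 3-methylbutanoate
Product: 14 (3R,3aS,4S,8R,8aS)-3,8-dihydroxy-6,8a-dimethyl-3-(propan-2-yl)-1,2,3,3a,4,5,8,8a-octahydroazulen-4-yl 3-methylbutanoate
Conditions: second-generation Grubbs catalyst (5 mol%), CH2Cl2 (2 mM), 40 °C
Reagents that add atoms: none
Why: Ring-closing metathesis between the vinyl carbinol and the 1,1-disubstituted alkene closes the seven-membered ring across the pre-set trans-1,2-disubstituted cyclopentane and forms the trisubstituted C8=C9 bond, which is necessarily cis in the ring.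

Step 8
Reactants: 14 (3R,3aS,4S,8R,8aS)-3,8-dihydroxy-6,8a-dimethyl-3-(propan-2-yl)-1,2,3,3a,4,5,8,8a-octahydroazulen-4-yl 3-methylbutanoate
Product: 15 (1S,4R,5S,6S,8R,9S,10S)-8,9-epoxy-4,10-dihydroxydaucan-6-yl 3-methylbutanoate (8α,9α-epoxide; 10α-hydroxyl)
Conditions: VO(acac)2 (5 mol%), t-BuOOH (1.5 equiv), CH2Cl2, 0 °C to rt
Reagents that add atoms: tert-butyl hydroperoxide CC(C)(C)OO
Why: Hydroxyl-directed vanadium-catalysed epoxidation delivers oxygen to the face syn to the allylic C10 hydroxyl and so sets the 8α,9α-epoxide (C8 R, C9 S).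

Step 9
Reactants: 15 (1S,4R,5S,6S,8R,9S,10S)-8,9-epoxy-4,10-dihydroxydaucan-6-yl 3-methylbutanoate
Product: 16 (1S,4R,5S,6S,8R,9S,10S)-10-acetoxy-8,9-epoxy-4-hydroxydaucan-6-yl 3-methylbutanoate (CNP0137153.1)
Conditions: Ac2O (3 equiv), DMAP (0.2 equiv), pyridine, rt
Reagents that add atoms: acetic anhydride CC(=O)OC(C)=O
Why: DMAP-catalysed acetylation esterifies the secondary C10 hydroxyl while the tertiary C4 hydroxyl and the epoxide do not react; no stereocenter changes.

**Compound list**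
1 | 3-methylbut-3-en-1-ol | CC(=C)CCO | starting material
2 | 3-methylbut-3-enal | CC(=C)CC=O | intermediate
3 | 3-methylcyclopent-2-en-1-one | CC1=CC(=O)CC1 | starting material
4 | 2-{[(3R)-3-methyl-3-(4,4,5,5-tetramethyl-1,3,2-dioxaborolan-2-yl)cyclopent-1-en-1-yl]oxy}-4,4,5,5-tetramethyl-1,3,2-dioxaborolane (boron enolate) | CC1(C)OB(OC1(C)C)OC2=C[C@](C)(CC2)B3OC(C)(C)C(C)(C)O3 | intermediate
5 | O-pinacolboryl derivative of 6 at the C6 oxygen (boron aldolate) | CC1(C)OB(OC1(C)C)[C@@]2(C)CCC(=O)[C@@H]2[C@@H](OB3OC(C)(C)C(C)(C)O3)CC(C)=C | intermediate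
6 | (2S,3R)-2-[(1S)-1-hydroxy-3-methylbut-3-en-1-yl]-3-methyl-3-(4,4,5,5-tetramethyl-1,3,2-dioxaborolan-2-yl)cyclopentan-1-one | CC1(C)OB(OC1(C)C)[C@@]2(C)CCC(=O)[C@@H]2[C@@H](O)CC(C)=C | intermediate
7 | (1R,2S,3R)-2-[(1S)-1-hydroxy-3-methylbut-3-en-1-yl]-3-methyl-1-(propan-2-yl)-3-(4,4,5,5-tetramethyl-1,3,2-dioxaborolan-2-yl)cyclopentan-1-ol | CC1(C)OB(OC1(C)C)[C@@]2(C)CC[C@@](O)(C(C)C)[C@@H]2[C@@H](O)CC(C)=C | intermediate
8 | methoxyallene (1-methoxypropa-1,2-diene) | C=C=COC | starting material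
9 | trilithium salt of the boronate complex of 7 carrying a 1-methoxyallen-1-yl group on boron, both hydroxyls as alkoxides | [Li+].[Li+].[Li+].C=C=C(OC)[B-]1(OC(C)(C)C(C)(C)O1)[C@@]2(C)CC[C@@]([O-])(C(C)C)[C@@H]2[C@@H]([O-])CC(C)=C | intermediate
10 | (1R,2S,3S)-2-[(1S)-1-hydroxy-3-methylbut-3-en-1-yl]-3-[1-methoxy-1-(4,4,5,5-tetramethyl-1,3,2-dioxaborolan-2-yl)prop-2-en-1-yl]-3-methyl-1-(propan-2-yl)cyclopentan-1-ol (both configurations at the boron-bearing carbon) | C=CC(OC)(B1OC(C)(C)C(C)(C)O1)[C@@]2(C)CC[C@@](O)(C(C)C)[C@@H]2[C@@H](O)CC(C)=C | intermediate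
11 | 1-[(1S,2S,3R)-3-hydroxy-2-[(1S)-1-hydroxy-3-methylbut-3-en-1-yl]-1-methyl-3-(propan-2-yl)cyclopentyl]prop-2-en-1-one | C=CC(=O)[C@@]1(C)CC[C@@](O)(C(C)C)[C@@H]1[C@@H](O)CC(C)=C | intermediate
12 | (1S)-1-[(1S,2R,5S)-2-hydroxy-5-methyl-2-(propan-2-yl)-5-(prop-2-enoyl)cyclopentyl]-3-methylbut-3-en-1-yl 3-methylbutanoate | C=CC(=O)[C@@]1(C)CC[C@@](O)(C(C)C)[C@@H]1[C@@H](OC(=O)CC(C)C)CC(C)=C | intermediate
13 | (1S)-1-[(1S,2R,5S)-2-hydroxy-5-[(1R)-1-hydroxyprop-2-en-1-yl]-5-methyl-2-(propan-2-yl)cyclopentyl]-3-methylbut-3-en-1-yl 3-methylbutanoate | C=C[C@@H](O)[C@@]1(C)CC[C@@](O)(C(C)C)[C@@H]1[C@@H](OC(=O)CC(C)C)CC(C)=C | intermediate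
14 | (3R,3aS,4S,8R,8aS)-3,8-dihydroxy-6,8a-dimethyl-3-(propan-2-yl)-1,2,3,3a,4,5,8,8a-octahydroazulen-4-yl 3-methylbutanoate | O[C@@H]1C=C(C)C[C@H](OC(=O)CC(C)C)[C@@H]2[C@]1(C)CC[C@@]2(O)C(C)C | intermediate
15 | (1S,4R,5S,6S,8R,9S,10S)-8,9-epoxy-4,10-dihydroxydaucan-6-yl 3-methylbutanoate | O[C@@H]1[C@@H]2O[C@]2(C)C[C@H](OC(=O)CC(C)C)[C@@H]2[C@]1(C)CC[C@@]2(O)C(C)C | intermediate
16 | (1S,4R,5S,6S,8R,9S,10S)-10-acetoxy-8,9-epoxy-4-hydroxydaucan-6-yl 3-methylbutanoate | CC(=O)O[C@@H]1[C@@H]2O[C@]2(C)C[C@H](OC(=O)CC(C)C)[C@@H]2[C@]1(C)CC[C@@]2(O)C(C)C | target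

**Totals**
Total step count: 9. Longest linear sequence: 9 steps (1 → 16); 8 steps from enone 3.

**Steps most likely to fail, with fallbacks**

Step 4 (key step). The boronic ester is tertiary and crowded, and the shift creates a fully substituted carbon next to the new quaternary center. Complex 9 may simply lose methoxyallene on protonation, or the vinyl ketone may be attacked during oxidation. The fallback sets out from 7 and comes back at 11. Allyl chloride and LiN(i-Pr)2 in THF at −78 °C generate α-chloroallyllithium in the presence of 7. Its boronate rearranges with loss of chloride (Matteson-type homologation with a smaller, hydrogen-bearing carbenoid, again with retention at C1) to the secondary allylboronic ester (1R,2S,3R)-2-[(1S)-1-hydroxy-3-methylbut-3-en-1-yl]-3-methyl-1-(propan-2-yl)-3-[1-(4,4,5,5-tetramethyl-1,3,2-dioxaborolan-2-yl)prop-2-en-1-yl]cyclopentan-1-ol F4. Oxidation with NaBO3 gives (1R,2S,3S)-2-[(1S)-1-hydroxy-3-methylbut-3-en-1-yl]-3-(1-hydroxyprop-2-en-1-yl)-3-methyl-1-(propan-2-yl)cyclopentan-1-ol F5 as a mixture at C10. MnO2 in CH2Cl2 then oxidises only the allylic C10 hydroxyl and gives 11; the C10 configuration is set afterwards in step 6 as before.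

Step 2. The pinacolboron enolate may be too unreactive, the base may isomerise aldehyde 2 to the conjugated enal, and the facial preference anti to boron (rather than anti to methyl) is argued, not proven. The fallback sets out from 3 and comes back at 6. The borylation is run as in step 2 but enolate 4 is quenched with methanol, giving (3R)-3-methyl-3-(4,4,5,5-tetramethyl-1,3,2-dioxaborolan-2-yl)cyclopentan-1-one F1. IBX in DMSO at 70 °C dehydrogenates the only side that can form an enone, giving (4S)-4-methyl-4-(4,4,5,5-tetramethyl-1,3,2-dioxaborolan-2-yl)cyclopent-2-en-1-one F2. LiN(i-Pr)2 then ZnCl2 gives the single possible α′-enolate, which adds to 2 at −78 °C to give (4R,5S)-5-[(1S)-1-hydroxy-3-methylbut-3-en-1-yl]-4-methyl-4-(4,4,5,5-tetramethyl-1,3,2-dioxaborolan-2-yl)cyclopent-2-en-1-one F3. Conjugate reduction of the ring double bond with [(Ph3P)CuH]6 returns 6. This fixes regiochemistry and trapping but not the facial question.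

Step 3. The ketone is hindered and carries a free β-hydroxyl, so enolization, retro-aldol or β-hydride reduction by the isopropyl reagent may compete, and the reagent may attack boron. The fallback sets out from 6 and comes back at 7 without a new intermediate: a samarium Barbier reaction (2-iodopropane, SmI2, catalytic NiI2, THF, 0 °C), which adds the isopropyl group through a non-basic organosamarium/ketyl pathway with chelation by the β-hydroxyl.

**Further compounds**
F1 | step 2 | (3R)-3-methyl-3-(4,4,5,5-tetramethyl-1,3,2-dioxaborolan-2-yl)cyclopentan-1-one | O=C1C[C@](C)(CC1)B1OC(C)(C)C(C)(C)O1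
F2 | step 2 | (4S)-4-methyl-4-(4,4,5,5-tetramethyl-1,3,2-dioxaborolan-2-yl)cyclopent-2-en-1-one | O=C1C[C@](C)(C=C1)B1OC(C)(C)C(C)(C)O1
F3 | step 2 | (4R,5S)-5-[(1S)-1-hydroxy-3-methylbut-3-en-1-yl]-4-methyl-4-(4,4,5,5-tetramethyl-1,3,2-dioxaborolan-2-yl)cyclopent-2-en-1-one | CC1(C)OB(OC1(C)C)[C@@]2(C)C=CC(=O)[C@@H]2[C@@H](O)CC(C)=C
F0 | step 3 | none | none
F4 | step 4 | (1R,2S,3R)-2-[(1S)-1-hydroxy-3-methylbut-3-en-1-yl]-3-methyl-1-(propan-2-yl)-3-[1-(4,4,5,5-tetramethyl-1,3,2-dioxaborolan-2-yl)prop-2-en-1-yl]cyclopentan-1-ol (both C10 epimers) | C=CC(B1OC(C)(C)C(C)(C)O1)[C@@]2(C)CC[C@@](O)(C(C)C)[C@@H]2[C@@H](O)CC(C)=C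
F5 | step 4 | (1R,2S,3S)-2-[(1S)-1-hydroxy-3-methylbut-3-en-1-yl]-3-(1-hydroxyprop-2-en-1-yl)-3-methyl-1-(propan-2-yl)cyclopentan-1-ol (both C10 epimers) | C=CC(O)[C@@]1(C)CC[C@@](O)(C(C)C)[C@@H]1[C@@H](O)CC(C)=C
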